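**Retrosynthetic overview**
1. Target 15 ← 14 by global O-demethylation; 14 is the same fuchsone with both phenols as methyl ethers.
2. 14 ← hindered aryl triflate 10 + tosylhydrazone 12 by a new Pd carbene coupling ending in dearomative 1,6-elimination; this makes the aryl–C(methide) bond and the quinone methide together.
3. 10 ← iodo triflate 8 + alkyne 9 by iodide-selective Sonogashira coupling; 8 ← biphenylol 3 by carbamate-directed ortho-lithiation/iodination, hydrolysis and triflation.
4. 3 ← 2-bromo-5-methylphenol 1 + boronic acid 2 by Suzuki coupling.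
5. No ring is built de novo: all four benzene rings are bought, and the cyclohexadienone ring arises by dearomatisation of a phenol ring in the key step.

Assumption: the target SMILES has no stereocentre and no stereodescriptor (the dienone ring is symmetric, so the exocyclic C=C has no E/Z isomers), so the compound is treated as achiral and needs no stereocontrol.

**Route**

Step 1
Reactants: 1 2-bromo-5-methylphenol; 2 (4-methoxyphenyl)boronic acid
Product: 3 4'-methoxy-4-methyl-[1,1'-biphenyl]-2-ol
Conditions: Pd(PPh3)4 (3 mol %), K2CO3, dioxane/H2O, 90 °C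
Reagents that add atoms: none
Why: Suzuki–Miyaura coupling of an unhindered aryl bromide, which tolerates the free phenol.

Step 2
Reactants: 3 4'-methoxy-4-methyl-[1,1'-biphenyl]-2-ol
Product: 4 4'-methoxy-4-methyl-[1,1'-biphenyl]-2-yl diethylcarbamate
Conditions: NaH, THF, 0 °C; Et2NCOCl, 0 °C → rt
Reagents that add atoms: diethylcarbamoyl chloride, CCN(CC)C(=O)Cl
Why: O-carbamoylation of the sodium phenoxide installs the strongest oxygen-based directing group for the next step.

Step 3
Reactants: 4 4'-methoxy-4-methyl-[1,1'-biphenyl]-2-yl diethylcarbamate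
Product: 6 3-iodo-4'-methoxy-4-methyl-[1,1'-biphenyl]-2-yl diethylcarbamate, via lithiated carbamate 5 (not isolated)
Conditions: s-BuLi, TMEDA, THF, −78 °C; then I2, −78 °C → rt
Reagents that add atoms: iodine, II
Why: Directed ortho-metalation; the only free position ortho to the carbamate is C3 (between the carbamate and the methyl group), the carbamate outcompetes the methoxy group at −78 °C, and the aryllithium is trapped by iodine before any anionic Fries rearrangement.

Step 4
Reactants: 6 3-iodo-4'-methoxy-4-methyl-[1,1'-biphenyl]-2-yl diethylcarbamate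
Product: 7 3-iodo-4'-methoxy-4-methyl-[1,1'-biphenyl]-2-ol
Conditions: NaOH, EtOH/H2O, reflux; then dilute HCl
Reagents that add atoms: none
Why: Base hydrolysis of the aryl carbamate; the aryl iodide and the methyl ether are inert to hydroxide.

Step 5
Reactants: 7 3-iodo-4'-methoxy-4-methyl-[1,1'-biphenyl]-2-ol
Product: 8 3-iodo-4'-methoxy-4-methyl-[1,1'-biphenyl]-2-yl trifluoromethanesulfonate
Conditions: Tf2O, pyridine, CH2Cl2, 0 °C → rt
Reagents that add atoms: trifluoromethanesulfonic anhydride, O=S(=O)(OS(=O)(=O)C(F)(F)F)C(F)(F)F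
Why: Standard O-triflation; doing it before the alkyne is introduced avoids a free ortho-alkynylphenol that could close to a benzofuran.

Step 6
Reactants: 8 3-iodo-4'-methoxy-4-methyl-[1,1'-biphenyl]-2-yl trifluoromethanesulfonate; 9 1-ethynyl-4-methoxybenzene
Product: 10 4'-methoxy-3-[(4-methoxyphenyl)ethynyl]-4-methyl-[1,1'-biphenyl]-2-yl trifluoromethanesulfonate
Conditions: PdCl2(PPh3)2 (3 mol %), CuI (5 mol %), Et3N, THF, rt → 45 °C
Reagents that add atoms: none
Why: Sonogashira coupling; with a PPh3-ligated catalyst the C–I bond reacts far faster than the doubly flanked C–OTf bond, so the triflate is kept for step 8.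

Step 7
Reactants: 11 (4-hydroxyphenyl)(phenyl)methanone (4-hydroxybenzophenone)
Product: 12 N'-[(4-hydroxyphenyl)(phenyl)methylidene]-4-methylbenzenesulfonohydrazide (E/Z mixture, both isomers give the same diazo compound)
Conditions: TsNHNH2, cat. HCl, EtOH, reflux
Reagents that add atoms: 4-methylbenzenesulfonohydrazide (tosylhydrazide), Cc1ccc(cc1)S(=O)(=O)NN
Why: Acid-catalysed condensation of an unhindered diaryl ketone with tosylhydrazide; the hydrazone crystallises from ethanol.

Step 8
Reactants: 10 4'-methoxy-3-[(4-methoxyphenyl)ethynyl]-4-methyl-[1,1'-biphenyl]-2-yl trifluoromethanesulfonate; 12 N'-[(4-hydroxyphenyl)(phenyl)methylidene]-4-methylbenzenesulfonohydrazide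
Product: 14 4-[{4'-methoxy-3-[(4-methoxyphenyl)ethynyl]-4-methyl-[1,1'-biphenyl]-2-yl}(phenyl)methylidene]cyclohexa-2,5-dien-1-one, via diazo phenolate 13 (not isolated)
Conditions: Pd2(dba)3 (2.5 mol %), XPhos (10 mol %), LiOt-Bu (3 equiv), 1,4-dioxane, 100 °C
Reagents that add atoms: none
Why: Proposed new method: base converts 12 into the diazo phenolate 13 (Bamford–Stevens), which is captured by the aryl–Pd(II) species from oxidative addition of triflate 10 to give a Pd carbene; 1,1-migratory insertion of the aryl group gives a triarylmethyl–Pd(II) intermediate that has no β-hydrogen, so the para-phenolate pushes electrons through its ring and expels Pd(0) (dearomative 1,6-elimination), which forms the aryl–C(methide) bond and the quinone methide in one operation; the closest known reaction type is the Pd-catalysed cross-coupling of N-tosylhydrazones with aryl (pseudo)halides (Barluenga coupling) and its hydride-terminated reductive variant that gives triarylmethanes.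

Step 9
Reactants: 14 4-[{4'-methoxy-3-[(4-methoxyphenyl)ethynyl]-4-methyl-[1,1'-biphenyl]-2-yl}(phenyl)methylidene]cyclohexa-2,5-dien-1-one
Product: 15 selaginellin A, 4-[{4'-hydroxy-3-[(4-hydroxyphenyl)ethynyl]-4-methyl-[1,1'-biphenyl]-2-yl}(phenyl)methylidene]cyclohexa-2,5-dien-1-one
Conditions: BBr3, CH2Cl2, −78 → 0 °C; then H2O
Reagents that add atoms: none
Why: Lewis-acid cleavage of the two aryl methyl ethers; the quinone methide is held as its O-borylated trityl cation during the reaction and returns on aqueous work-up, since 4-hydroxytrityl species collapse to the fuchsone.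

**Compound list**
1 | 2-bromo-5-methylphenol | Cc1ccc(Br)c(O)c1 | starting material
2 | (4-methoxyphenyl)boronic acid | COc1ccc(B(O)O)cc1 | starting material
3 | 4'-methoxy-4-methyl-[1,1'-biphenyl]-2-ol | Cc1ccc(-c2ccc(OC)cc2)c(O)c1 | intermediate
4 | 4'-methoxy-4-methyl-[1,1'-biphenyl]-2-yl diethylcarbamate | CCN(CC)C(=O)Oc1cc(C)ccc1-c1ccc(OC)cc1 | intermediate
5 | 3-lithio-4'-methoxy-4-methyl-[1,1'-biphenyl]-2-yl diethylcarbamate | CCN(CC)C(=O)Oc1c([Li])c(C)ccc1-c1ccc(OC)cc1 | intermediate (not isolated)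
6 | 3-iodo-4'-methoxy-4-methyl-[1,1'-biphenyl]-2-yl diethylcarbamate | CCN(CC)C(=O)Oc1c(I)c(C)ccc1-c1ccc(OC)cc1 | intermediate
7 | 3-iodo-4'-methoxy-4-methyl-[1,1'-biphenyl]-2-ol | Cc1ccc(-c2ccc(OC)cc2)c(O)c1I | intermediate
8 | 3-iodo-4'-methoxy-4-methyl-[1,1'-biphenyl]-2-yl trifluoromethanesulfonate | Cc1ccc(-c2ccc(OC)cc2)c(OS(=O)(=O)C(F)(F)F)c1I | intermediate
9 | 1-ethynyl-4-methoxybenzene | C#Cc1ccc(OC)cc1 | starting material
10 | 4'-methoxy-3-[(4-methoxyphenyl)ethynyl]-4-methyl-[1,1'-biphenyl]-2-yl trifluoromethanesulfonate | Cc1ccc(-c2ccc(OC)cc2)c(OS(=O)(=O)C(F)(F)F)c1C#Cc1ccc(OC)cc1 | intermediate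
11 | (4-hydroxyphenyl)(phenyl)methanone | O=C(c1ccccc1)c1ccc(O)cc1 | starting material
12 | N'-[(4-hydroxyphenyl)(phenyl)methylidene]-4-methylbenzenesulfonohydrazide (E/Z mixture) | Cc1ccc(cc1)S(=O)(=O)NN=C(c1ccccc1)c1ccc(O)cc1 | intermediate
13 | lithium 4-[diazo(phenyl)methyl]phenolate | [Li+].[O-]c1ccc(cc1)C(=[N+]=[N-])c1ccccc1 | intermediate (not isolated)
14 | 4-[{4'-methoxy-3-[(4-methoxyphenyl)ethynyl]-4-methyl-[1,1'-biphenyl]-2-yl}(phenyl)methylidene]cyclohexa-2,5-dien-1-one | Cc1ccc(-c2ccc(OC)cc2)c(C(=C2C=CC(=O)C=C2)c2ccccc2)c1C#Cc1ccc(OC)cc1 | intermediate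
15 | selaginellin A (achiral) | Cc1ccc(-c2ccc(O)cc2)c(C(=C2C=CC(=O)C=C2)c2ccccc2)c1C#Cc1ccc(O)cc1 | target

**Step count**
Total steps: 9. Longest linear sequence: 8 (steps 1–6, 8, 9); step 7 is a one-step side branch.

**Three steps most likely to fail, each with a fallback**

Step 8 (the proposed new step). The risks are that the very crowded triarylmethyl–Pd intermediate does not form, or that it is diverted by C–H palladation of the neighbouring anisyl ring to a 9,9-diarylfluorene. Alkoxide or phenoxide could also cleave the triflate S–O bond. The fallback uses known chemistry, sets out from triflate 10 and re-enters at target 15. Carbonylative Suzuki coupling of 10 with boronic acid 2 under CO (Pd(OAc)2/di(1-adamantyl)-n-butylphosphine, K2CO3, dioxane, 90 °C) gives {4'-methoxy-3-[(4-methoxyphenyl)ethynyl]-4-methyl-[1,1'-biphenyl]-2-yl}(4-methoxyphenyl)methanone F1. Addition of phenyllithium (THF, −78 → 0 °C) gives the racemic tertiary alcohol {4'-methoxy-3-[(4-methoxyphenyl)ethynyl]-4-methyl-[1,1'-biphenyl]-2-yl}(4-methoxyphenyl)(phenyl)methanol F2. BBr3 (CH2Cl2, −78 → 0 °C, then water) removes all three methyl groups, and the 4-hydroxytrityl alcohol loses water to give 15 directly.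

Step 3. Lithiation between the carbamate and the methyl group is hindered; metalation ortho to the methoxy group or on the 2'-position of the other ring could compete. The fallback sets out from phenol 3 and re-enters at triflate 10, making the alkyne by homologation instead of by iodination. Magnesium-mediated ortho-formylation of 3 (MgCl2, Et3N, paraformaldehyde, MeCN, reflux) is ortho-specific and gives 2-hydroxy-4'-methoxy-4-methyl-[1,1'-biphenyl]-3-carbaldehyde F3. Triflation (Tf2O, pyridine, CH2Cl2, 0 °C) gives 3-formyl-4'-methoxy-4-methyl-[1,1'-biphenyl]-2-yl trifluoromethanesulfonate F4. Seyferth–Gilbert homologation with the Ohira–Bestmann reagent (dimethyl (1-diazo-2-oxopropyl)phosphonate, K2CO3, MeOH, 0 °C → rt) gives 3-ethynyl-4'-methoxy-4-methyl-[1,1'-biphenyl]-2-yl trifluoromethanesulfonate F5. Sonogashira coupling of F5 with 4-iodoanisole (PdCl2(PPh3)2, CuI, Et3N, rt) gives 10.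

Step 9. BBr3 turns the fuchsone into a trityl-type cation that could cyclise onto the neighbouring aryl ring (fluorene formation), and the alkyne could be bromoborated. The fallback sets out from 14 and re-enters at 15, with the quinone methide masked in its reduced form during demethylation. NaBH4 (THF/MeOH, 0 °C) adds hydride 1,6 to 14 and gives racemic 4-[{4'-methoxy-3-[(4-methoxyphenyl)ethynyl]-4-methyl-[1,1'-biphenyl]-2-yl}(phenyl)methyl]phenol F6. BBr3 (CH2Cl2, −78 → 0 °C) then gives racemic 4-[{4'-hydroxy-3-[(4-hydroxyphenyl)ethynyl]-4-methyl-[1,1'-biphenyl]-2-yl}(phenyl)methyl]phenol F7. DDQ (1.0 equiv, CH2Cl2, 0 °C) oxidises the 4-hydroxytriarylmethane C–H of F7 back to the quinone methide 15.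

**Further compounds**
F1 | step 8 | {4'-methoxy-3-[(4-methoxyphenyl)ethynyl]-4-methyl-[1,1'-biphenyl]-2-yl}(4-methoxyphenyl)methanone | Cc1ccc(-c2ccc(OC)cc2)c(C(=O)c2ccc(OC)cc2)c1C#Cc1ccc(OC)cc1
F2 | step 8 | {4'-methoxy-3-[(4-methoxyphenyl)ethynyl]-4-methyl-[1,1'-biphenyl]-2-yl}(4-methoxyphenyl)(phenyl)methanol (racemic) | Cc1ccc(-c2ccc(OC)cc2)c(C(O)(c2ccccc2)c2ccc(OC)cc2)c1C#Cc1ccc(OC)cc1
F3 | step 3 | 2-hydroxy-4'-methoxy-4-methyl-[1,1'-biphenyl]-3-carbaldehyde | Cc1ccc(-c2ccc(OC)cc2)c(O)c1C=O
F4 | step 3 | 3-formyl-4'-methoxy-4-methyl-[1,1'-biphenyl]-2-yl trifluoromethanesulfonate | Cc1ccc(-c2ccc(OC)cc2)c(OS(=O)(=O)C(F)(F)F)c1C=O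
F5 | step 3 | 3-ethynyl-4'-methoxy-4-methyl-[1,1'-biphenyl]-2-yl trifluoromethanesulfonate | Cc1ccc(-c2ccc(OC)cc2)c(OS(=O)(=O)C(F)(F)F)c1C#C
F6 | step 9 | 4-[{4'-methoxy-3-[(4-methoxyphenyl)ethynyl]-4-methyl-[1,1'-biphenyl]-2-yl}(phenyl)methyl]phenol (racemic) | Cc1ccc(-c2ccc(OC)cc2)c(C(c2ccccc2)c2ccc(O)cc2)c1C#Cc1ccc(OC)cc1
F7 | step 9 | 4-[{4'-hydroxy-3-[(4-hydroxyphenyl)ethynyl]-4-methyl-[1,1'-biphenyl]-2-yl}(phenyl)methyl]phenol (racemic) | Cc1ccc(-c2ccc(O)cc2)c(C(c2ccccc2)c2ccc(O)cc2)c1C#Cc1ccc(O)cc1
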